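**Retrosynthetic overview**

1. The butenolide is attached last: C12–C13 by B-alkyl Suzuki coupling with 4-bromofuran-2(5H)-one, on a C11=C12 vinyl group that comes from Stille coupling of a C8=C9 enol triflate.
2. Ring A is made by ring contraction. C4 is a quaternary ring carbon carrying the C18 methyl and the one-carbon oxygenated arm C19, and it sits next to the C3 methylene. That is the retron of an epoxide-to-aldehyde (Meinwald/semipinacol) shift: in the precursor C19 is a ring member between C3 and C4 of a cycloheptene oxide, and C3 migrates from C19 to C4 (7 → 6).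
3. The seven-membered carbocycle (C10-C1-C2-C3-C19-C4-C5) is closed by RCM (C4=C19) between the carvone isopropenyl group and a C10 homoallylic arm; C2 is set by Brown allylation.
4. Ring B is (S)-carvone. C5 comes from the pool, C10 from two alkylations (arm first, then CH3 anti to isopropenyl, which fixes the cis ring fusion), and the 6α-oxygen from γ-oxidation followed by L-Selectride reduction.
5. Order of ring formation: ring B (carvone) → seven-membered carbocycle (RCM) → ring A (contraction) → butenolide (coupled intact).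

Key step: step 11

Remark: labdane numbering of the target is used for all intermediates (α/β as in the usual drawing with the C10 methyl β); the SMILES is read as the 5,10-cis-fused decalin with 5β-H, 10β-CH3, 2α-OH, 6α-OH, 4α-CH3 and 4β-CH2OAc (2R,4S,5S,6S,10S in this numbering), and the route is designed for that diastereomer.

**Route**

Step 1
Reactants: 1 (S)-(+)-carvone; 2 2-bromo-N-methoxy-N-methylacetamide
Product: 3 N-methoxy-N-methyl-2-[3-methyl-2-oxo-6-(prop-1-en-2-yl)cyclohex-3-en-1-yl]acetamide (major epimer: amide arm trans to isopropenyl)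
Conditions: LDA, THF, −78 °C; then 2, −78 → −20 °C
Reagents that add atoms: none
Why: Kinetic α′-deprotonation of the enone gives the cross-conjugated lithium dienolate, which is C-alkylated by the α-bromo amide (SN2 enolate alkylation); the new C10–H centre should form mainly trans to the isopropenyl group and is erased in step 2.

Step 2
Reactants: 3 Weinreb amide (C10–H)
Product: 4 N-methoxy-N-methyl-2-[1,3-dimethyl-2-oxo-6-(prop-1-en-2-yl)cyclohex-3-en-1-yl]acetamide (10β-CH3 trans to the 5α-isopropenyl group)
Conditions: LDA, THF/DMPU, −78 °C; MeI, −78 → 0 °C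
Reagents that add atoms: iodomethane CI
Why: The ketone α′-H is far more acidic than the amide CH2, and the resulting tetrasubstituted enolate should be methylated anti to the pseudoaxial C5 isopropenyl group (the established second alkylation of 6-substituted carvones), which sets C10 with CH3 trans and the acetamide arm cis to isopropenyl, i.e. the future cis ring fusion.

Step 3
Reactants: 4 α′-quaternary enone
Product: 6 γ-hydroxy enone (6-hydroxy derivative of 4; OH expected β i.e. trans to isopropenyl), via trimethylsilyl dienol ether 5 (not isolated)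
Conditions: TMSOTf, Et3N, CH2Cl2, 0 °C; crude 5, then DMDO (1.05 equiv), acetone/CH2Cl2, −78 °C; aq. citric acid work-up
Reagents that add atoms: dimethyldioxirane CC1(C)OO1
Why: With C10 quaternary only γ-enolisation is possible, and the terminal C6=C7 bond of the 1-silyloxy-1,3-diene is epoxidised and collapses to the γ-hydroxy enone (vinylogous Rubottom oxidation); the C6 configuration does not matter because C6 is oxidised in step 4.

Step 4
Reactants: 6 γ-hydroxy enone
Product: 7 ene-dione (6-oxo derivative of 4; 2-ene-1,4-dione)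
Conditions: Dess–Martin periodinane, NaHCO3, CH2Cl2, 0 °C → rt
Reagents that add atoms: none
Why: Dess–Martin oxidation of the secondary allylic alcohol under buffered, non-enolising conditions should give the ene-dione without epimerising C5 or moving the isopropenyl double bond into conjugation.

Step 5
Reactants: 7 ene-dione
Product: 10 6α-TBS ether C8=C9 enol triflate Weinreb amide, via dilithium C9-enolate C6-alkoxide 8 (not isolated), via lithium C6-alkoxide enol triflate 9 (not isolated)
Conditions: L-Selectride (2.2 equiv), THF, −78 °C; Comins' reagent (1.1 equiv), −78 °C; TBSOTf (1.5 equiv), −78 → −40 °C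
Reagents that add atoms: Comins' reagent [N-(5-chloro-2-pyridyl)bis(trifluoromethanesulfonimide)] Clc1ccc(nc1)N(S(=O)(=O)C(F)(F)F)S(=O)(=O)C(F)(F)F; tert-butyldimethylsilyl triflate CC(C)(C)[Si](C)(C)OS(=O)(=O)C(F)(F)F
Why: Conjugate reduction with enolate trapping: hydride should add 1,4 at the unsubstituted C7 terminus to give the C9 enolate regiospecifically, and a second hydride should reduce the C6 ketone by equatorial attack (syn to H5, anti to the axial C10 arm) to give the alcohol cis to the neighbouring isopropenyl group (6α, the usual cis selectivity of Selectride with 2-substituted cyclohexanones); the enolate is O-triflated and the alkoxide O-silylated at −78 °C before it can attack the amide.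

Step 6
Reactants: 10 Weinreb amide
Product: 11 aldehyde (C2 = CHO on the C10–CH2 arm)
Conditions: DIBAL-H (1.3 equiv), THF, −78 °C; Rochelle salt work-up
Reagents that add atoms: none
Why: DIBAL reduction of a Weinreb amide stops at the chelated hemiaminal and releases the aldehyde on work-up; enol triflate, silyl ether and isopropenyl group are inert at −78 °C.

Step 7
Reactants: 11 aldehyde
Product: 12 homoallylic alcohol (C2 carbinol S in this open-chain compound; it becomes the 2α-OH)
Conditions: (−)-Ipc2B(allyl), Et2O, −78 °C; then pH 7 buffer, 30% H2O2, MeOH, 0 °C → rt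
Reagents that add atoms: (−)-B-allyldiisopinocampheylborane C=CCB([C@@H]1C[C@@H]2C[C@H]([C@H]1C)C2(C)C)[C@@H]1C[C@@H]2C[C@H]([C@H]1C)C2(C)C
Why: Brown allylboration through a chair Zimmerman–Traxler transition state; the (+)-α-pinene-derived reagent should add to the Si face of the aldehyde under reagent control and so set C2.

Step 8
Reactants: 12 homoallylic alcohol
Product: 13 bis-TBS ether (2-OTBS and 6-OTBS; terminal vinyl and isopropenyl groups)
Conditions: TBSOTf, 2,6-lutidine, CH2Cl2, −78 → 0 °C
Reagents that add atoms: tert-butyldimethylsilyl triflate CC(C)(C)[Si](C)(C)OS(=O)(=O)C(F)(F)F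
Why: Standard silylation of a secondary alcohol; no stereocentre is touched.

Step 9
Reactants: 13 diene
Product: 14 cis-fused bicyclo[5.4.0]undecadiene (cycloheptene C4(CH3)=C19H; ring B enol triflate)
Conditions: Grubbs II (5–10 mol %), toluene (5 mM), 80 °C
Reagents that add atoms: none
Why: Ring-closing metathesis between the monosubstituted and the 1,1-disubstituted olefin closes the trisubstituted cycloheptene; it is possible because the C10 arm and the C5 isopropenyl group are cis, and the tetrasubstituted enol triflate olefin does not take part.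

Step 10
Reactants: 14 cycloheptene
Product: 15 4β,19β-epoxide
Conditions: mCPBA, NaHCO3, CH2Cl2, −20 → 0 °C
Reagents that add atoms: meta-chloroperbenzoic acid OOC(=O)c1cccc(Cl)c1
Why: Prilezhaev epoxidation of the only electron-rich olefin (the enol triflate olefin is deactivated); attack is expected on the convex β face that carries H5, anti to the C5–C6 bond with its OTBS group and to the 2α-OTBS group.

Step 11
Reactants: 15 4β,19β-epoxide
Product: 16 ring-contracted aldehyde (cis-decalin; C4 with 4β-CHO and 4α-CH3)
Conditions: MABR [methylaluminium bis(4-bromo-2,6-di-tert-butylphenoxide), 20 mol %, from Me3Al and the phenol], CH2Cl2, −78 → −40 °C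
Reagents that add atoms: none
Why: The bulky aluminium Lewis acid binds the epoxide oxygen and ionises the tertiary C4–O bond, and the C19–C3 ring bond shifts to C4 on the face opposite the leaving oxygen, so C19 leaves the ring as the aldehyde carbon (Meinwald/semipinacol 1,2-alkyl shift). The closest known reaction is the MABR-promoted rearrangement of trisubstituted epoxides such as 1-methylcycloalkene oxides to α-quaternary aldehydes with ring contraction. Ring A (C4-C3-C2-C1-C10-C5) is closed by this 1,2-shift inside the seven-membered ring (7 → 6), not by a new cyclisation. The new quaternary stereocentre C4 is set stereospecifically with inversion: C3 enters α where the β-oxygen left, C19 ends β and the C18 methyl stays α, so the epoxide configuration from step 10 is the controlling element. The step needs ionisation at C4 rather than C19 and alkyl shift rather than hydride shift from C19; the tertiary C4, the bulky aluminium reagent (which favours alkyl migration to aldehydes) and the release of seven-ring strain should secure both.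

Step 12
Reactants: 16 aldehyde
Product: 17 primary alcohol (19-OH)
Conditions: NaBH4, MeOH/THF, 0 °C
Reagents that add atoms: none
Why: Borohydride reduction of the neopentyl aldehyde; enol triflate and silyl ethers are untouched and no stereocentre is formed.

Step 13
Reactants: 17 primary alcohol
Product: 18 19-acetate
Conditions: Ac2O, pyridine, DMAP (cat.), CH2Cl2, rt
Reagents that add atoms: acetic anhydride CC(=O)OC(C)=O
Why: DMAP-catalysed acetylation of the only free hydroxyl group.

Step 14
Reactants: 18 enol triflate
Product: 19 9-vinyl diene (C8(CH3)=C9–CH=CH2)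
Conditions: tributyl(vinyl)stannane, Pd(PPh3)4 (5 mol %), LiCl, THF, 65 °C
Reagents that add atoms: tributyl(vinyl)stannane C=C[Sn](CCCC)(CCCC)CCCC
Why: Stille coupling of the enol triflate under neutral conditions; the position of the tetrasubstituted C8=C9 bond is fixed by the triflate.

Step 15
Reactants: 19 9-vinyl diene; 20 4-bromofuran-2(5H)-one
Product: 22 2,6-bis-TBS ether of the target, via B-alkyl-9-BBN borane 21 (not isolated)
Conditions: 9-BBN-H, THF, 0 °C → rt; then 20, Pd(dppf)Cl2 (5 mol %), AsPh3, aq. K3PO4, DMF, rt → 50 °C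
Reagents that add atoms: none
Why: 9-BBN should add anti-Markovnikov to the terminal vinyl group only (the tetrasubstituted C8=C9 bond is inert), and B-alkyl Suzuki–Miyaura coupling with the β-bromobutenolide forms the C12–C13 bond.

Step 16
Reactants: 22 bis-TBS ether
Product: 23 CNP0201970.1 (target)
Conditions: HF·pyridine, pyridine/THF, 0 °C → rt
Reagents that add atoms: none
Why: Buffered fluoride cleavage of both secondary TBS ethers; the neopentyl acetate and the butenolide should survive these non-basic conditions, so no acyl migration is expected.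

**Compound list**

1 | (S)-(+)-carvone | C=C(C)[C@H]1CC=C(C)C(=O)C1 | starting material
2 | 2-bromo-N-methoxy-N-methylacetamide | BrCC(=O)N(C)OC | starting material
3 | N-methoxy-N-methyl-2-[3-methyl-2-oxo-6-(prop-1-en-2-yl)cyclohex-3-en-1-yl]acetamide (arm trans to isopropenyl) | C=C(C)[C@H]1CC=C(C)C(=O)[C@@H]1CC(=O)N(C)OC | intermediate
4 | N-methoxy-N-methyl-2-[1,3-dimethyl-2-oxo-6-(prop-1-en-2-yl)cyclohex-3-en-1-yl]acetamide (10β-CH3 trans to 5α-isopropenyl) | C=C(C)[C@H]1CC=C(C)C(=O)[C@@]1(C)CC(=O)N(C)OC | intermediate
5 | trimethylsilyl dienol ether of 4 (C9-OTMS; C9=C8–C7=C6) | C=C(C)[C@H]1C=CC(C)=C(O[Si](C)(C)C)[C@@]1(C)CC(=O)N(C)OC | intermediate (not isolated)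
6 | γ-hydroxy enone (6β-OH) | C=C(C)[C@H]1[C@H](O)C=C(C)C(=O)[C@@]1(C)CC(=O)N(C)OC | intermediate
7 | ene-dione (6-oxo) | C=C(C)[C@H]1C(=O)C=C(C)C(=O)[C@@]1(C)CC(=O)N(C)OC | intermediate
8 | dilithium C9-enolate C6α-alkoxide | C=C(C)[C@H]1[C@@H]([O-])CC(C)=C([O-])[C@@]1(C)CC(=O)N(C)OC.[Li+].[Li+] | intermediate (not isolated)
9 | lithium C6α-alkoxide of the C8=C9 enol triflate | C=C(C)[C@H]1[C@@H]([O-])CC(C)=C(OS(=O)(=O)C(F)(F)F)[C@@]1(C)CC(=O)N(C)OC.[Li+] | intermediate (not isolated)
10 | 6α-TBS ether C8=C9 enol triflate Weinreb amide | C=C(C)[C@H]1[C@@H](O[Si](C)(C)C(C)(C)C)CC(C)=C(OS(=O)(=O)C(F)(F)F)[C@@]1(C)CC(=O)N(C)OC | intermediate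
11 | aldehyde (C10–CH2–CHO) | C=C(C)[C@H]1[C@@H](O[Si](C)(C)C(C)(C)C)CC(C)=C(OS(=O)(=O)C(F)(F)F)[C@@]1(C)CC=O | intermediate
12 | homoallylic alcohol (future 2α-OH) | C=C(C)[C@H]1[C@@H](O[Si](C)(C)C(C)(C)C)CC(C)=C(OS(=O)(=O)C(F)(F)F)[C@@]1(C)C[C@@H](O)CC=C | intermediate
13 | bis-TBS ether | C=C(C)[C@H]1[C@@H](O[Si](C)(C)C(C)(C)C)CC(C)=C(OS(=O)(=O)C(F)(F)F)[C@@]1(C)C[C@@H](O[Si](C)(C)C(C)(C)C)CC=C | intermediate
14 | cis-fused bicyclo[5.4.0]undecadiene (C4=C19 cycloheptene) | CC1=CC[C@H](O[Si](C)(C)C(C)(C)C)C[C@]2(C)C(OS(=O)(=O)C(F)(F)F)=C(C)C[C@H](O[Si](C)(C)C(C)(C)C)[C@H]12 | intermediate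
15 | 4β,19β-epoxide | C[C@]12O[C@H]1C[C@H](O[Si](C)(C)C(C)(C)C)C[C@]3(C)C(OS(=O)(=O)C(F)(F)F)=C(C)C[C@H](O[Si](C)(C)C(C)(C)C)[C@H]23 | intermediate
16 | ring-contracted aldehyde (cis-decalin; 4β-CHO 4α-CH3) | O=C[C@@]1(C)C[C@H](O[Si](C)(C)C(C)(C)C)C[C@]2(C)C(OS(=O)(=O)C(F)(F)F)=C(C)C[C@H](O[Si](C)(C)C(C)(C)C)[C@H]12 | intermediate
17 | 19-alcohol | OC[C@@]1(C)C[C@H](O[Si](C)(C)C(C)(C)C)C[C@]2(C)C(OS(=O)(=O)C(F)(F)F)=C(C)C[C@H](O[Si](C)(C)C(C)(C)C)[C@H]12 | intermediate
18 | 19-acetate | CC(=O)OC[C@@]1(C)C[C@H](O[Si](C)(C)C(C)(C)C)C[C@]2(C)C(OS(=O)(=O)C(F)(F)F)=C(C)C[C@H](O[Si](C)(C)C(C)(C)C)[C@H]12 | intermediate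
19 | 9-vinyl diene | CC(=O)OC[C@@]1(C)C[C@H](O[Si](C)(C)C(C)(C)C)C[C@]2(C)C(C=C)=C(C)C[C@H](O[Si](C)(C)C(C)(C)C)[C@H]12 | intermediate
20 | 4-bromofuran-2(5H)-one | BrC1=CC(=O)OC1 | starting material
21 | B-alkyl-9-BBN borane (boron on C12) | CC(=O)OC[C@@]1(C)C[C@H](O[Si](C)(C)C(C)(C)C)C[C@]2(C)C(CCB3C4CCCC3CCC4)=C(C)C[C@H](O[Si](C)(C)C(C)(C)C)[C@H]12 | intermediate (not isolated)
22 | 2,6-bis-TBS ether of the target | CC(=O)OC[C@@]1(C)C[C@H](O[Si](C)(C)C(C)(C)C)C[C@]2(C)C(CCC3=CC(=O)OC3)=C(C)C[C@H](O[Si](C)(C)C(C)(C)C)[C@H]12 | intermediate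
23 | CNP0201970.1 | CC(=O)OC[C@@]1(C)C[C@H](O)C[C@]2(C)C(CCC3=CC(=O)OC3)=C(C)C[C@H](O)[C@H]12 | target

**Totals and risks**

Total step count: 16. Longest linear sequence: 16 steps, from (S)-carvone (1) to 23.

Steps most likely to fail:

Step 11. The 1,2-hydride shift from C19 to C4 may outrun the ring-bond shift and give the seven-membered ketone; proton loss from the C4 cation and a lower Lewis-acid turnover caused by the silyl ether and triflate oxygens are further risks. The fallback is a Favorskii ring contraction, also 7 → 6, that sets out from epoxide 15. A hydride-shift-selective Lewis acid (LiClO4, benzene/ether) should give the C19 cycloheptanone F1. Acid-catalysed bromination (PhNMe3Br3, THF) at the more substituted α-carbon from the β face should give the tertiary α-bromo ketone F2. NaOMe in Et2O should then close the C3 enolate onto C4 with inversion and open the cyclopropanone toward the less substituted carbanion, giving the methyl ester F3 (4β-CO2Me, 4α-CH3). DIBAL-H reduction of F3 comes back to the route at alcohol 17.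

Step 5. The first hydride may add at C8 instead of C7 or reduce a carbonyl 1,2 in the wrong order, the C6 alkoxide may lactonise onto the amide before it is silylated, and facial selectivity at C6 may be incomplete. The fallback separates the events and sets out from ene-dione 7. Zn/AcOH should reduce the ene-dione double bond to the saturated 1,4-diketone F4. L-Selectride (1 equiv, −78 °C) should reduce the less hindered C6 ketone, and in-situ TBSOTf should give the 6α-silyloxy ketone F5. KHMDS with PhNTf2 should enolise the C9 ketone toward C8 (the only α-hydrogen) and give the enol triflate, coming back to the route at 10.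

Step 10. Poor facial selectivity in the epoxidation is the risk: attack from the α face would, after the stereospecific shift, end in the C4 epimer. The fallback uses the wrong-face preference and sets out from olefin 14. NBS in aqueous acetone should form the bromonium ion on the α face, and water should open it at the tertiary C4 from the β face to give bromohydrin F6 (4β-OH, 19α-Br). K2CO3 in MeOH should close it with inversion at C19, coming back to the route at the 4β,19β-epoxide 15.

**Further compounds**

F1 | step 11 | C19 cycloheptanone from hydride shift (4-H α, 4-CH3 β) | C[C@H]1C(=O)C[C@H](O[Si](C)(C)C(C)(C)C)C[C@]2(C)C(OS(=O)(=O)C(F)(F)F)=C(C)C[C@H](O[Si](C)(C)C(C)(C)C)[C@H]12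
F2 | step 11 | tertiary α-bromo ketone (4β-Br, 4α-CH3) | C[C@]1(Br)C(=O)C[C@H](O[Si](C)(C)C(C)(C)C)C[C@]2(C)C(OS(=O)(=O)C(F)(F)F)=C(C)C[C@H](O[Si](C)(C)C(C)(C)C)[C@H]12
F3 | step 11 | ring-contracted methyl ester (4β-CO2CH3, 4α-CH3) | COC(=O)[C@@]1(C)C[C@H](O[Si](C)(C)C(C)(C)C)C[C@]2(C)C(OS(=O)(=O)C(F)(F)F)=C(C)C[C@H](O[Si](C)(C)C(C)(C)C)[C@H]12
F4 | step 5 | saturated 1,4-diketone (C8 epimers) | C=C(C)[C@H]1C(=O)CC(C)C(=O)[C@@]1(C)CC(=O)N(C)OC
F5 | step 5 | 6α-silyloxy C9 ketone (C8 epimers) | C=C(C)[C@H]1[C@@H](O[Si](C)(C)C(C)(C)C)CC(C)C(=O)[C@@]1(C)CC(=O)N(C)OC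
F6 | step 10 | bromohydrin (4β-OH, 19α-Br) | C[C@]1(O)[C@H](Br)C[C@H](O[Si](C)(C)C(C)(C)C)C[C@]2(C)C(OS(=O)(=O)C(F)(F)F)=C(C)C[C@H](O[Si](C)(C)C(C)(C)C)[C@H]12
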